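**Compound numbers used throughout**
1 methyl acetoacetate; 2 prenyl bromide; 3 methyl 2-prenylacetoacetate; 4 its methoxymethyl enol ether; 5 the silyl ketene acetal diene; 6 methyl propiolate; 7 cycloadduct; 8 aryl silyl ether; 9 phenol ester; 10 methyl ether ester; 11 benzylic alcohol; 12 ring B aldehyde; 13 3,4-dihydroxyacetophenone; 14 its bis-MOM ether; 15 aldol; 16 tris-MOM chalcone; 17 licoagrochalcone C.
Ring B atoms: C1 carries the propenone chain, C2 the methoxy group, C3 the prenyl group, C4 the hydroxyl; C5 and C6 carry hydrogen.

Remark on the chemistry (assumption): 4 and 5 are drawn as single geometric isomers (E in both). Isomer mixtures are acceptable, because both double bonds are absorbed into the arene in step 4. Compounds 3, 7 and 15 are racemic and their stereocenters do not survive.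

## Analysis of the target

Licoagrochalcone C (17) is an open-chain 1,3-diarylpropenone. Ring A, a 3,4-dihydroxyphenyl group, sits on the carbonyl carbon. Ring B sits on the β-carbon and carries, in order, the enone chain on C1, a methoxy group on C2, a prenyl group on C3 and a hydroxyl on C4, with hydrogen on C5 and C6. There is no stereocenter; the only stereochemical element is the E enone double bond, which is also the more stable geometry. The sensitive groups are the prenyl olefin next to the C4 phenol (acid can close a chroman, and hydrogenation is excluded), the enone (conjugate addition, reduction), and the catechol, which oxidizes readily in base. The difficulty lies in ring B: four contiguous substituents, with the prenyl group wedged between two oxygens that must be told apart, one methylated and one free. Substitution of a resorcinol-type arene does not deliver this pattern cleanly. The strategy rests on the observation that the sequence carbon, oxygen, prenyl, oxygen on C1 to C4, with bare C5 and C6, maps atom for atom onto a 2-prenylacetoacetate-derived 1,3-dioxygenated diene (C2 to C5) and a terminal alkynoate (C1 and C6). Ring B can therefore be built by benzannulation instead of being substituted.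

## Retrosynthetic reasoning

17 ⇒ 16. The last operation is the release of the three phenols, so the first cut is at the three O–CH2 acetal bonds. Free phenols cannot be carried through the enone-forming step: phenoxide formation would switch off the aldehyde of ring B and expose the catechol of ring A to oxidation. Acetal ethers tolerate base, hydride and the oxidation, and they fall to dilute acid. The forward step has to cleave three acetals without protonating the prenyl olefin beside the C4 oxygen.

16 ⇒ 12 + 14 (through 15). The Cα=Cβ double bond of the enone is cut. This is the one bond between the two halves whose formation follows the natural polarity of the pieces: an enolizable methyl ketone on ring A and a non-enolizable aldehyde on ring B. It also divides the molecule into parts of similar size. Cutting an aryl–carbon bond instead would require an organometallic coupling beside four ether oxygens and would not simplify ring B. The forward condensation has to give the E olefin, which is reached by equilibration through 15.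

14 ⇒ 13. Ring A needs only protection of its two phenols.

12 ⇒ 11 ⇒ 10 ⇒ 9. No skeletal bond is cut here; the oxidation level at C1 and the state of O2 are adjusted. The formyl carbon is traced back through the benzylic alcohol 11 to the ester carbon of 10, and the O2 methyl group is removed to uncover the phenol of 9. This is done because 9 is what a benzannulation with an alkynoate delivers: an ester on C1 and, beside it, a free hydroxyl on C2 that is already distinct from the protected oxygen on C4. The forward steps must methylate a hindered, hydrogen-bonded phenol and pass from ester to aldehyde without touching the olefin.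

9 ⇒ 5 + 6 (through 8 and 7). Ring B is opened at C1–C2 and at C5–C6. These cuts keep C2, C3, C4 and C5 together in one four-carbon unit that carries oxygen, prenyl and oxygen in the right order. C1 with its carbon substituent and the bare C6 go into a two-carbon unit. Any other pair of cuts would separate the prenyl carbon from one of its oxygen-bearing neighbours. The gain is large: the ring, its substitution pattern and the difference between O2 and O4 come from one step, and no arene has to be substituted regioselectively. The forward reaction must join the electron-rich diene 5 to the alkynoate 6 in the orientation that puts the ester carbon next to the ketal carbon. Adduct 7 must then aromatize with loss of the methoxy group from C2, the silyl group being shed from 8 afterwards.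

5 ⇒ 4 ⇒ 3 ⇒ 1 + 2. Diene 5 is the doubly enolized form of a β-keto ester. The O–Si bond is cut to reveal the conjugated ester 4, the acetal O–C bond to reveal keto ester 3, and finally the C–C bond between the α-carbon and the prenyl group, which leads to 1 and 2. The prenyl group is thus attached at the most acidic position of 1, the carbon that becomes C3 of ring B. The two enolization steps have to be directed to oxygen, first at the ketone and then, through the methyl group, at the ester.

## Alternatives that were turned down

Alternative 1: The ring B C1–Cβ bond is disconnected by way of a 2-arylbenzopyrylium salt.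
- Forward key step: 2-allyl-3-(benzyloxy)phenol A1 and 1-[3,4-bis(benzyloxy)phenyl]prop-2-yn-1-one A2 are combined in acetic acid containing HPF6. The arene position ortho to the hydroxyl of A1 attacks the terminal carbon of the protonated ynone, and the hydroxyl then condenses with the carbonyl. The product is 8-allyl-7-(benzyloxy)-2-[3,4-bis(benzyloxy)phenyl]chromenylium hexafluorophosphate A3. Base-induced opening of the pyrylium ring, methylation of the phenol so released, exchange of allyl for prenyl by olefin cross metathesis and debenzylation would follow.
- For it: it is convergent and bonds ring B to the three-carbon bridge at an unfunctionalized arene position. Opening the heterocycle places the carbonyl on ring A and the free oxygen on C2 exactly as required. On directness at C1 it is stronger than the chosen route, which spends two redox steps on that carbon.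
- Against it: A1 has two activated positions and only one of them can close the ring. A strong protic acid acts on an allyl group and three benzyl ethers. The opened enone is born as the Z isomer in a pH-dependent equilibrium with cyclic forms. The prenyl terminus must be made late, by metathesis beside the enone. Three benzyl groups must be removed without hydrogenation, which means a Lewis acid next to a prenyl group ortho to a phenol.
- Comparison: the chosen strategy installs the prenyl group in its first step, keeps strong acid away from every olefin, and fixes the ring B pattern by the connectivity of 5 and 6 and not by the site selectivity of an electrophilic substitution.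

Alternative 2: Both bonds to the carbonyl carbon are disconnected in a three-component carbonylative Heck reaction.
- Forward key step: 4-iodo-1,2-bis(methoxymethoxy)benzene A4 and the styrene 1-ethenyl-2-methoxy-4-(methoxymethoxy)-3-(3-methylbut-2-enyl)benzene A5 are joined under CO pressure by Pd(OAc)2, di(1-adamantyl)-n-butylphosphine and NEt3. Oxidative addition of A4 to zerovalent palladium, CO insertion, insertion of A5 and β-hydride elimination give (E)-1-[3,4-bis(methoxymethoxy)phenyl]-3-[2-methoxy-4-(methoxymethoxy)-3-(3-methylbut-2-enyl)phenyl]prop-2-en-1-one A6, which is the same compound as 16.
- For it: no enolate and no hydroxide are involved, the olefin geometry follows from syn elimination, and the endgame after A6 is unchanged. As an enone-forming step it is as strong as the condensation used here and gentler toward base-sensitive groups.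
- Against it: it leaves open how the tetrasubstituted ring B is made. A5 would in practice come from 12 by methylenation, so everything in the chosen route is still needed, plus one step, an iodinated ring A partner and pressure equipment. Direct, non-carbonylative arylation of the electron-rich styrene competes.
- Comparison: the chosen strategy spends its key step on ring B, where the structural difficulty lies, and closes the enone without a metal.

Alternative 3: The C1–C6 bond of ring B is disconnected, the ring being folded from an open chain.
- Forward key step: methyl (6E)-7-methoxy-3,5-dioxo-4-(3-methylbut-2-enyl)hept-6-enoate A7 is treated with KOH in methanol. The carbanion at C2 of the chain adds to C7, methoxide leaves, and the cyclohexadienone enolizes to methyl 2,4-dihydroxy-3-(3-methylbut-2-enyl)benzoate A8.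
- For it: regiochemistry is dictated by the connectivity of the chain and not by orbital coefficients, so on regiochemical certainty it is stronger than a cycloaddition. The reagents are cheap and nothing is moisture-sensitive.
- Against it: A7 is a polyenolized tricarbonyl compound with the prenyl group between two ketones. Its assembly needs acylation at an already substituted carbon and would probably take more than the three steps that lead to 5. Under hydroxide the most acidic site is C4, not C2. Closure through an enolate oxygen onto C7 to a 4-pyranone and retro-Claisen cleavage compete. A8 has both phenols free, so O4 must be protected selectively in a further step.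
- Comparison: the chosen strategy gives 9 with O2 free and O4 masked in the ring-forming step itself, under neutral thermal conditions.

Key step: step 4

## Route

Step 1
Reactants: 1 methyl acetoacetate; 2 prenyl bromide (1-bromo-3-methylbut-2-ene)
Product: 3 methyl 2-acetyl-5-methylhex-4-enoate (methyl 2-prenylacetoacetate, racemic)
Conditions: NaH, THF, 0 °C; then 2, 0 °C → rt (1 in slight excess)
Reagents that add atoms: none
Why: Acetoacetic ester alkylation: the stabilized sodium enolate is C-alkylated by the allylic bromide in an SN2 reaction, and a slight excess of 1 over base and bromide should suppress dialkylation; the new stereocenter is racemic and disappears in step 2.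

Step 2
Reactants: 3 methyl 2-acetyl-5-methylhex-4-enoate
Product: 4 methyl (E)-3-(methoxymethoxy)-2-(3-methylbut-2-enyl)but-2-enoate
Conditions: NaH, THF/DMPU, 0 °C; MeOCH2Cl, 0 °C → rt
Reagents that add atoms: chloromethyl methyl ether, COCCl
Why: Enol ether formation by O-alkylation of a β-keto ester enolate with a hard α-chloro ether in a cation-solvating medium; the fully substituted α-carbon disfavours C-attack, and the dissociated enolate should give mainly the E isomer, whose methyl group lies cis to the ester.

Step 3
Reactants: 4 methyl (E)-3-(methoxymethoxy)-2-(3-methylbut-2-enyl)but-2-enoate
Product: 5 (1E)-1-methoxy-3-(methoxymethoxy)-2-(3-methylbut-2-enyl)-1-(trimethylsilyloxy)buta-1,3-diene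
Conditions: LiN(i-Pr)2, THF, −78 °C; Me3SiCl, −78 °C → rt; pentane, filtration, used crude
Reagents that add atoms: chlorotrimethylsilane, C[Si](C)(C)Cl
Why: Brassard-type diene synthesis: kinetic γ-deprotonation of the β-alkoxy enoate, guided by the ester carbonyl, gives the extended enolate, which the hard silyl chloride traps on oxygen; there is no α-hydrogen, so the methyl group is the only site that leads to a conjugated anion.

Step 4
Reactants: 5 (1E)-1-methoxy-3-(methoxymethoxy)-2-(3-methylbut-2-enyl)-1-(trimethylsilyloxy)buta-1,3-diene; 6 methyl propiolate
Product: 9 methyl 2-hydroxy-4-(methoxymethoxy)-3-(3-methylbut-2-enyl)benzoate, via cycloadduct 7 (not isolated), via aryl silyl ether 8 (not isolated)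
Conditions: PhMe, 80 → 110 °C, sealed tube; then MeOH, K2CO3 (cat.), rt
Reagents that add atoms: none
Why: This is a normal-electron-demand Diels–Alder reaction of the trioxygenated diene 5 with the acetylenic ester 6, concerted but strongly asynchronous: the CH2 terminus of 5 bonds to the β-carbon of 6 first (C5–C6), and the ketene acetal carbon then bonds to the ester-bearing carbon (C1–C2). Ring B is thereby closed by [4+2] cycloaddition, both ring bonds arising in the one step, to give cyclohexa-1,4-diene 7. A 1,4-elimination of methanol across the mixed ketal carbon C2 and C5–H of 7 aromatizes the ring to silyl ether 8, whose O–Si bond is cleaved by methanolysis in the work-up; should the O–Si bond break first, collapse of the ketal leads to the same phenol. The closest known reaction type is the benzannulation of 1-alkoxy-1-silyloxy-3-alkoxybuta-1,3-dienes (Brassard- and Chan-type dienes) with propiolates and acetylenedicarboxylates, which gives resorcylates. The selectivity that matters is regiochemistry: all three oxygen donors raise the HOMO coefficient at the unsubstituted CH2 terminus and the LUMO of 6 is largest at its β-carbon, so the ester should end on C1 beside the ketal-derived C2. The trisubstituted prenyl olefin is unactivated and should not compete as a dienophile, and either ketene acetal geometry leads to the same arene. The only stereocenter formed, the ketal carbon of 7, is racemic and is erased on aromatization. O2 emerges as a free, ester-chelated phenol and O4 as a methoxymethyl ether, so the two oxygens are distinguished from this point on.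

Step 5
Reactants: 9 methyl 2-hydroxy-4-(methoxymethoxy)-3-(3-methylbut-2-enyl)benzoate
Product: 10 methyl 2-methoxy-4-(methoxymethoxy)-3-(3-methylbut-2-enyl)benzoate
Conditions: MeI, K2CO3, DMF, 40 °C
Reagents that add atoms: iodomethane, CI
Why: Williamson O-methylation of the phenoxide; the hydrogen bond to the ester and the flanking prenyl group slow the reaction, but a polar aprotic solvent and a small, reactive electrophile should overcome this, and the aryl MOM ether and the ester are inert to carbonate.

Step 6
Reactants: 10 methyl 2-methoxy-4-(methoxymethoxy)-3-(3-methylbut-2-enyl)benzoate
Product: 11 [2-methoxy-4-(methoxymethoxy)-3-(3-methylbut-2-enyl)phenyl]methanol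
Conditions: i-Bu2AlH, CH2Cl2, −78 → 0 °C; aq. KNaC4H4O6
Reagents that add atoms: none
Why: Reduction of the benzoate ester to the primary alcohol by a neutral aluminium hydride; the acetal, the aryl ethers and the isolated olefin are not reduced.

Step 7
Reactants: 11 [2-methoxy-4-(methoxymethoxy)-3-(3-methylbut-2-enyl)phenyl]methanol
Product: 12 2-methoxy-4-(methoxymethoxy)-3-(3-methylbut-2-enyl)benzaldehyde
Conditions: MnO2 (activated, excess), CH2Cl2, rt
Reagents that add atoms: none
Why: Heterogeneous benzylic oxidation with MnO2 stops at the aldehyde and leaves the prenyl olefin and the acetal untouched.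

Step 8
Reactants: 13 3,4-dihydroxyacetophenone
Product: 14 1-[3,4-bis(methoxymethoxy)phenyl]ethanone
Conditions: MeOCH2Cl, K2CO3, acetone, 0 °C → rt
Reagents that add atoms: chloromethyl methyl ether, COCCl
Why: Methoxymethyl protection of both phenols by O-alkylation of the phenoxides; carbonate does not enolize the ketone to a useful extent.

Step 9
Reactants: 12 2-methoxy-4-(methoxymethoxy)-3-(3-methylbut-2-enyl)benzaldehyde; 14 1-[3,4-bis(methoxymethoxy)phenyl]ethanone
Product: 16 (E)-1-[3,4-bis(methoxymethoxy)phenyl]-3-[2-methoxy-4-(methoxymethoxy)-3-(3-methylbut-2-enyl)phenyl]prop-2-en-1-one, via aldol 15 (not isolated)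
Conditions: KOH, EtOH/H2O, rt
Reagents that add atoms: none
Why: Claisen–Schmidt condensation: the enolate of methyl ketone 14 adds to the non-enolizable aldehyde 12 to give aldol 15, which loses water by an E1cB elimination; the E enone is the thermodynamic product, and the racemic carbinol center of 15 is destroyed in the dehydration.

Step 10
Reactants: 16 (E)-1-[3,4-bis(methoxymethoxy)phenyl]-3-[2-methoxy-4-(methoxymethoxy)-3-(3-methylbut-2-enyl)phenyl]prop-2-en-1-one
Product: 17 licoagrochalcone C, (E)-1-(3,4-dihydroxyphenyl)-3-[4-hydroxy-2-methoxy-3-(3-methylbut-2-enyl)phenyl]prop-2-en-1-one
Conditions: 3 M aq. HCl, MeOH, rt → 40 °C, Ar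
Reagents that add atoms: none
Why: Acid-catalysed transacetalization of the three aryl MOM ethers to the solvent; an acetal oxygen is far more readily protonated by dilute acid than a trisubstituted olefin, so cleavage should precede attack on the prenyl group if acid strength, temperature and time are kept low.

## Compound list

1 | methyl acetoacetate (methyl 3-oxobutanoate) | CC(=O)CC(=O)OC | starting material
2 | prenyl bromide (1-bromo-3-methylbut-2-ene) | CC(C)=CCBr | starting material
3 | methyl 2-acetyl-5-methylhex-4-enoate (racemic) | CC(=O)C(CC=C(C)C)C(=O)OC | intermediate
4 | methyl (E)-3-(methoxymethoxy)-2-(3-methylbut-2-enyl)but-2-enoate | COC(=O)/C(CC=C(C)C)=C(\C)OCOC | intermediate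
5 | (1E)-1-methoxy-3-(methoxymethoxy)-2-(3-methylbut-2-enyl)-1-(trimethylsilyloxy)buta-1,3-diene | CO/C(O[Si](C)(C)C)=C(/CC=C(C)C)C(=C)OCOC | intermediate
6 | methyl propiolate (methyl prop-2-ynoate) | C#CC(=O)OC | starting material
7 | cycloadduct, methyl 6-methoxy-4-(methoxymethoxy)-5-(3-methylbut-2-enyl)-6-(trimethylsilyloxy)cyclohexa-1,4-diene-1-carboxylate (racemic, not isolated) | COC(=O)C1=CCC(OCOC)=C(CC=C(C)C)C1(OC)O[Si](C)(C)C | intermediate
8 | aryl silyl ether, methyl 4-(methoxymethoxy)-3-(3-methylbut-2-enyl)-2-(trimethylsilyloxy)benzoate (not isolated) | COC(=O)c1ccc(OCOC)c(CC=C(C)C)c1O[Si](C)(C)C | intermediate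
9 | methyl 2-hydroxy-4-(methoxymethoxy)-3-(3-methylbut-2-enyl)benzoate | COC(=O)c1ccc(OCOC)c(CC=C(C)C)c1O | intermediate
10 | methyl 2-methoxy-4-(methoxymethoxy)-3-(3-methylbut-2-enyl)benzoate | COC(=O)c1ccc(OCOC)c(CC=C(C)C)c1OC | intermediate
11 | [2-methoxy-4-(methoxymethoxy)-3-(3-methylbut-2-enyl)phenyl]methanol | COc1c(CO)ccc(OCOC)c1CC=C(C)C | intermediate
12 | 2-methoxy-4-(methoxymethoxy)-3-(3-methylbut-2-enyl)benzaldehyde | COc1c(C=O)ccc(OCOC)c1CC=C(C)C | intermediate
13 | 3,4-dihydroxyacetophenone | CC(=O)c1ccc(O)c(O)c1 | starting material
14 | 1-[3,4-bis(methoxymethoxy)phenyl]ethanone | CC(=O)c1ccc(OCOC)c(OCOC)c1 | intermediate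
15 | aldol, 1-[3,4-bis(methoxymethoxy)phenyl]-3-hydroxy-3-[2-methoxy-4-(methoxymethoxy)-3-(3-methylbut-2-enyl)phenyl]propan-1-one (racemic, not isolated) | COc1c(C(O)CC(=O)c2ccc(OCOC)c(OCOC)c2)ccc(OCOC)c1CC=C(C)C | intermediate
16 | (E)-1-[3,4-bis(methoxymethoxy)phenyl]-3-[2-methoxy-4-(methoxymethoxy)-3-(3-methylbut-2-enyl)phenyl]prop-2-en-1-one | COc1c(/C=C/C(=O)c2ccc(OCOC)c(OCOC)c2)ccc(OCOC)c1CC=C(C)C | intermediate
17 | licoagrochalcone C, (E)-1-(3,4-dihydroxyphenyl)-3-[4-hydroxy-2-methoxy-3-(3-methylbut-2-enyl)phenyl]prop-2-en-1-one | COc1c(/C=C/C(=O)c2ccc(O)c(O)c2)ccc(O)c1CC=C(C)C | target

## Step count and least certain steps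

Total: 10 steps. Longest linear sequence: 9 steps (steps 1 to 7, 9 and 10, from 1); the ring A branch adds step 8.

**Step 4 (key step).** The cycloaddition may be slow, because the fully substituted ketene acetal terminus forces an oxygen substituent into the inside position of the s-cis diene. The diene can then be lost by hydrolysis or desilylation back to 4. The first bond (C5–C6) may also form without ring closure, giving open-chain conjugate addition, and 6 may oligomerize at the temperature required.
Fallback (the arene is bought and the prenyl group is attached to it): it sets out from prenyl bromide 2 and comes back to the route at aldehyde 12. 2,4-Dihydroxybenzaldehyde F1 is C-prenylated with 2 in aqueous KOH at the position between the two oxygens, to give 2,4-dihydroxy-3-(3-methylbut-2-enyl)benzaldehyde F2. Throughput should be modest, since O-alkylation and attack at C5 compete, but the materials are cheap. The non-chelated 4-hydroxyl is then protected selectively with MeOCH2Cl and K2CO3 in acetone to give 2-hydroxy-4-(methoxymethoxy)-3-(3-methylbut-2-enyl)benzaldehyde F3. Methylation of the chelated 2-hydroxyl with MeI and K2CO3 in DMF gives 12. Steps 5 to 7 are then not needed.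

**Step 3 (together with step 2, which feeds it).** Deprotonation of 4 may be incomplete or misdirected. In any Z isomer formed in step 2 the methyl group is remote from the ester carbonyl that guides the base, and C-alkylation in step 2 lowers the supply of 4. Silylation may occur on carbon, and the diene may hydrolyse during isolation.

**Step 10.** The prenyl olefin may be protonated in the acidic medium, and the tertiary cation may be captured by the newly freed C4 phenol (ring closure to a chroman) or by the solvent. Slow cleavage of the last acetal prolongs the exposure.

## Further compounds

F1 | step 4 | 2,4-dihydroxybenzaldehyde | O=Cc1ccc(O)cc1O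
F2 | step 4 | 2,4-dihydroxy-3-(3-methylbut-2-enyl)benzaldehyde | O=Cc1ccc(O)c(CC=C(C)C)c1O
F3 | step 4 | 2-hydroxy-4-(methoxymethoxy)-3-(3-methylbut-2-enyl)benzaldehyde | COCOc1ccc(C=O)c(O)c1CC=C(C)C
A1 | alternative 1 | 2-allyl-3-(benzyloxy)phenol | C=CCc1c(O)cccc1OCc1ccccc1
A2 | alternative 1 | 1-[3,4-bis(benzyloxy)phenyl]prop-2-yn-1-one | C#CC(=O)c1ccc(OCc2ccccc2)c(OCc2ccccc2)c1
A3 | alternative 1 | 8-allyl-7-(benzyloxy)-2-[3,4-bis(benzyloxy)phenyl]chromenylium hexafluorophosphate | C=CCc1c(OCc2ccccc2)ccc2ccc(-c3ccc(OCc4ccccc4)c(OCc4ccccc4)c3)[o+]c12.F[P-](F)(F)(F)(F)F
A4 | alternative 2 | 4-iodo-1,2-bis(methoxymethoxy)benzene | COCOc1ccc(I)cc1OCOC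
A5 | alternative 2 | 1-ethenyl-2-methoxy-4-(methoxymethoxy)-3-(3-methylbut-2-enyl)benzene | C=Cc1ccc(OCOC)c(CC=C(C)C)c1OC
A6 | alternative 2 | (E)-1-[3,4-bis(methoxymethoxy)phenyl]-3-[2-methoxy-4-(methoxymethoxy)-3-(3-methylbut-2-enyl)phenyl]prop-2-en-1-one | COc1c(/C=C/C(=O)c2ccc(OCOC)c(OCOC)c2)ccc(OCOC)c1CC=C(C)C
A7 | alternative 3 | methyl (6E)-7-methoxy-3,5-dioxo-4-(3-methylbut-2-enyl)hept-6-enoate | COC(=O)CC(=O)C(CC=C(C)C)C(=O)/C=C/OC
A8 | alternative 3 | methyl 2,4-dihydroxy-3-(3-methylbut-2-enyl)benzoate | COC(=O)c1ccc(O)c(CC=C(C)C)c1O
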